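The route rests on disconnecting the C8–C9 bond of the seven-membered ring B (guaiane numbering). Ring A, with its C15 methyl, the C6 methylene and the C9/C10/C14 isopropenyl group on C1, is the carbon pattern of ring-contracted (S)-limonene, and this isopropenyl group lies where a C8 acyl radical reaches C9 in a 7-endo closure. In one operation the key step closes ring B, places the C8 ketone and sets C10. Its precursor is a limonene-derived cyclopentene carrying the isopropenyl group on C1 and, on C5, a side chain with the auxiliary-set C7 stereocenter, a C8 phenyl selenoester and a silyl-protected C11 carbinol.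

Key step: step 9

Remark: guaiane numbering is used for the bicyclic compounds (ring A five-membered, ring B seven-membered); the target is taken as (1R,7S,8R,10S), with H1, the C14 methyl, the C7 side chain and the C8 oxygen on one face of ring B; (S)-limonene supplies C1 as R and the (R)-benzyl auxiliary supplies C7 as R.

Step 1
Reactants: 1 (S)-limonene
Product: 3 (5R)-2-methyl-5-(prop-1-en-2-yl)cyclopent-1-ene-1-carbaldehyde, via keto-aldehyde 2 (not isolated)
Conditions: O3 (1.0 equiv), CH2Cl2/MeOH, −78 °C; Me2S, −78 °C → rt; then piperidine, AcOH, toluene, 80 °C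
Reagents that add atoms: ozone, [O-][O+]=O
Why: Ozonolysis with one equivalent of ozone cleaves the electron-rich trisubstituted ring alkene ahead of the 1,1-disubstituted isopropenyl group, and the amine-acid-mediated intramolecular aldol condensation of keto-aldehyde 2 (aldehyde enamine onto the methyl ketone, then dehydration) closes ring A, the stereocenter that becomes C1 being carried over unchanged from limonene.

Step 2
Reactants: 3 (5R)-2-methyl-5-(prop-1-en-2-yl)cyclopent-1-ene-1-carbaldehyde
Product: 4 [(5R)-2-methyl-5-(prop-1-en-2-yl)cyclopent-1-en-1-yl]methanol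
Conditions: NaBH4, CeCl3·7H2O, MeOH, 0 °C
Reagents that add atoms: none
Why: Luche reduction delivers hydride 1,2 to the enal and leaves both alkenes and the stereocenter untouched.

Step 3
Reactants: 4 [(5R)-2-methyl-5-(prop-1-en-2-yl)cyclopent-1-en-1-yl]methanol
Product: 5 (3R)-2-(bromomethyl)-1-methyl-3-(prop-1-en-2-yl)cyclopent-1-ene
Conditions: CBr4, PPh3, CH2Cl2, 0 °C
Reagents that add atoms: tetrabromomethane, BrC(Br)(Br)Br
Why: The Appel reaction converts the primary allylic alcohol into the bromide by SN2 displacement of the oxyphosphonium group under neutral conditions, which avoids acid-promoted allylic transposition or alkene isomerisation.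

Step 4
Reactants: 6 3-hydroxy-3-methylbutanoic acid
Product: 8 3-methyl-3-(triethylsilyloxy)butanoic acid, via bis-silyl derivative 7 (not isolated)
Conditions: Et3SiOTf (2.3 equiv), 2,6-lutidine, CH2Cl2, 0 °C → rt; then K2CO3, MeOH/H2O, 0 °C; aq. KHSO4 to pH 4
Reagents that add atoms: triethylsilyl trifluoromethanesulfonate, CC[Si](CC)(CC)OS(=O)(=O)C(F)(F)F
Why: The silyl triflate silylates both the tertiary hydroxyl and the carboxyl group, and the labile silyl ester is then hydrolysed selectively by carbonate while the tertiary triethylsilyl ether persists (silylation followed by selective silyl ester cleavage).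

Step 5
Reactants: 8 3-methyl-3-(triethylsilyloxy)butanoic acid; 9 (R)-4-benzyloxazolidin-2-one
Product: 11 (4R)-4-benzyl-3-[3-methyl-3-(triethylsilyloxy)butanoyl]-1,3-oxazolidin-2-one, via mixed pivalic anhydride 10 (not isolated)
Conditions: t-BuCOCl, Et3N, THF, −20 °C; then 9, LiCl, −20 °C → rt
Reagents that add atoms: none
Why: N-Acylation of the oxazolidinone through the mixed pivalic anhydride (LiCl and Et3N activate the NH) occurs at the less hindered of the two anhydride carbonyls, and the auxiliary stereocenter is not involved.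

Step 6
Reactants: 11 (4R)-4-benzyl-3-[3-methyl-3-(triethylsilyloxy)butanoyl]-1,3-oxazolidin-2-one; 5 (3R)-2-(bromomethyl)-1-methyl-3-(prop-1-en-2-yl)cyclopent-1-ene
Product: 13 (4R)-4-benzyl-3-[(2R)-3-methyl-2-{[(5R)-2-methyl-5-(prop-1-en-2-yl)cyclopent-1-en-1-yl]methyl}-3-(triethylsilyloxy)butanoyl]-1,3-oxazolidin-2-one, via sodium Z-enolate 12 (not isolated)
Conditions: NaN(SiMe3)2, THF, −78 °C; then 5, −78 → −40 °C
Reagents that add atoms: none
Why: Evans alkylation, in which NaN(SiMe3)2 gives the chelated Z-enolate 12, whose face opposite the benzyl group attacks the primary allylic bromide in an SN2 reaction (SN2' attack at the fully substituted ring carbon being hindered), which sets C7 as R.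

Step 7
Reactants: 13 (4R)-4-benzyl-3-[(2R)-3-methyl-2-{[(5R)-2-methyl-5-(prop-1-en-2-yl)cyclopent-1-en-1-yl]methyl}-3-(triethylsilyloxy)butanoyl]-1,3-oxazolidin-2-one
Product: 15 (2R)-3-methyl-2-{[(5R)-2-methyl-5-(prop-1-en-2-yl)cyclopent-1-en-1-yl]methyl}-3-(triethylsilyloxy)butanoic acid, via peroxy acid 14 (not isolated)
Conditions: LiOH, 30% H2O2, THF/H2O, 0 °C; aq. Na2SO3; 1 M HCl to pH 3, 0 °C
Reagents that add atoms: hydrogen peroxide, OO
Why: Hydroperoxide anion attacks the exocyclic imide carbonyl selectively even in hindered cases (auxiliary cleavage with LiOOH), the peroxy acid 14 is reduced by sulfite, the nucleophilic peroxide does not touch the unactivated alkenes, and C7 is not epimerised under these cold conditions.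

Step 8
Reactants: 15 (2R)-3-methyl-2-{[(5R)-2-methyl-5-(prop-1-en-2-yl)cyclopent-1-en-1-yl]methyl}-3-(triethylsilyloxy)butanoic acid
Product: 16 Se-phenyl (2R)-3-methyl-2-{[(5R)-2-methyl-5-(prop-1-en-2-yl)cyclopent-1-en-1-yl]methyl}-3-(triethylsilyloxy)butaneselenoate
Conditions: PhSeSePh, PBu3, CH2Cl2, rt
Reagents that add atoms: diphenyl diselenide, c1ccc(cc1)[Se][Se]c1ccccc1
Why: Activation of the acid as an acyloxyphosphonium salt by PBu3 and PhSeSePh followed by attack of selenolate gives the phenyl selenoester under neutral conditions (phosphine-diselenide selenoesterification) without epimerising C7 or disturbing the silyl ether.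

Step 9
Reactants: 16 Se-phenyl (2R)-3-methyl-2-{[(5R)-2-methyl-5-(prop-1-en-2-yl)cyclopent-1-en-1-yl]methyl}-3-(triethylsilyloxy)butaneselenoate
Product: 17 (1R,7R,10S)-11-(triethylsilyloxy)guai-4-en-8-one
Conditions: (Me3Si)3SiH, AIBN, benzene (5 mM), 80 °C, syringe-pump addition of silane and initiator
Reagents that add atoms: none
Why: The silyl radical abstracts the phenylseleno group of 16 to give the C8 acyl sigma radical, which adds to the unsubstituted terminus C9 of the isopropenyl group, and the resulting tertiary C10 radical takes a hydrogen atom from (Me3Si)3SiH to propagate the chain. The closest known reaction type is the endo-selective cyclisation of acyl radicals generated from phenyl selenoesters onto 1,1-disubstituted alkenes. Ring B closes in the 7-endo-trig mode through the new C8–C9 bond, the competing 6-exo mode being disfavoured because it would attack the fully substituted C10 and leave a primary radical. The new stereocenter C10 is set in the hydrogen transfer: with the planar ring A holding C2 pseudoequatorial and H1 pseudoaxial on ring B, the bulky silane should deliver hydrogen pseudoaxially on the face anti to H1 and away from the C7 side chain, so that the C14 methyl ends cis to H1 (10S). The step needs chemoselectivity over the tetrasubstituted C4=C5 alkene, which the acyl radical could reach only by 4-exo or 5-endo closure, and over premature reduction and decarbonylation, which high dilution, slow silane addition and the lower hydrogen-donor rate of (Me3Si)3SiH relative to tin hydrides should suppress, while C1 and C7 are not touched under these neutral conditions.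

Step 10
Reactants: 17 (1R,7R,10S)-11-(triethylsilyloxy)guai-4-en-8-one
Product: 18 (1R,7S,8R,10S)-11-(triethylsilyloxy)guai-4-en-8-ol
Conditions: LiBH(s-Bu)3, THF, −78 °C; then NaOH, H2O2, 0 °C
Reagents that add atoms: none
Why: The bulky hydride of LiBH(s-Bu)3 approaches the C8 carbonyl from the face opposite the adjacent C7 side chain (sterically controlled ketone reduction), giving the 8R alcohol with its hydroxyl cis to that side chain, and the cold, weakly basic conditions spare C7.

Step 11
Reactants: 18 (1R,7S,8R,10S)-11-(triethylsilyloxy)guai-4-en-8-ol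
Product: 19 (1R,7S,8R,10S)-guai-4-ene-8,11-diol
Conditions: HF·pyridine, pyridine, THF, 0 °C → rt
Reagents that add atoms: none
Why: Fluoride-driven cleavage of the Si–O bond (desilylation with buffered HF) frees the tertiary C11 hydroxyl without acid strong enough to ionise it, and any silyl group that had migrated to O8 in step 10 is removed as well, so both isomers converge on 19.

Step 12
Reactants: 19 (1R,7S,8R,10S)-guai-4-ene-8,11-diol
Product: 20 (1R,7S,8R,10S)-11-hydroxyguai-4-en-8-yl 2-methylprop-2-enoate
Conditions: methacrylic anhydride (1.2 equiv), Et3N, DMAP (cat.), CH2Cl2, 0 °C → rt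
Reagents that add atoms: methacrylic anhydride, C=C(C)C(=O)OC(=O)C(C)=C
Why: DMAP-catalysed acylation distinguishes the secondary C8 hydroxyl from the far more hindered tertiary C11 hydroxyl, so a slight excess of methacrylic anhydride should esterify C8 only, with retention at C8.

Step 13
Reactants: 20 (1R,7S,8R,10S)-11-hydroxyguai-4-en-8-yl 2-methylprop-2-enoate
Product: 21 (1R,7S,8R,10S)-11-acetoxyguai-4-en-8-yl 2-methylprop-2-enoate
Conditions: Ac2O (excess), DMAP, Et3N, CH2Cl2, 40 °C
Reagents that add atoms: acetic anhydride, CC(=O)OC(C)=O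
Why: DMAP-catalysed acetylation with excess anhydride and mild warming is the standard way to esterify a tertiary alcohol, and neither the methacrylate nor the tetrasubstituted alkene reacts under these conditions.

Step 14
Reactants: 21 (1R,7S,8R,10S)-11-acetoxyguai-4-en-8-yl 2-methylprop-2-enoate
Product: 22 (1R,7S,8R,10S)-11-acetoxy-3-oxoguai-4-en-8-yl 2-methylprop-2-enoate (CNP0318307.1)
Conditions: CrO3, 3,5-dimethylpyrazole, CH2Cl2, −20 °C
Reagents that add atoms: chromium trioxide, O=[Cr](=O)=O
Why: The CrO3–3,5-dimethylpyrazole complex (allylic oxidation by hexavalent chromium) converts an allylic ring methylene next to an electron-rich alkene into the enone, and of the allylic positions of C4=C5 the unhindered ring A methylene C3 should react in preference to C6, which is shielded by the neighbouring C7 and C8 substituents, and to the tertiary C1–H, while both esters and the electron-poor methacrylate alkene are inert.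

Compound list

1 | (S)-limonene | C=C(C)[C@H]1CCC(C)=CC1 | starting material
2 | (3S)-6-oxo-3-(prop-1-en-2-yl)heptanal | C=C(C)[C@H](CC=O)CCC(C)=O | intermediate
3 | (5R)-2-methyl-5-(prop-1-en-2-yl)cyclopent-1-ene-1-carbaldehyde | C=C(C)[C@H]1CCC(C)=C1C=O | intermediate
4 | [(5R)-2-methyl-5-(prop-1-en-2-yl)cyclopent-1-en-1-yl]methanol | C=C(C)[C@H]1CCC(C)=C1CO | intermediate
5 | (3R)-2-(bromomethyl)-1-methyl-3-(prop-1-en-2-yl)cyclopent-1-ene | C=C(C)[C@H]1CCC(C)=C1CBr | intermediate
6 | 3-hydroxy-3-methylbutanoic acid | CC(C)(O)CC(=O)O | starting material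
7 | triethylsilyl 3-methyl-3-(triethylsilyloxy)butanoate | CC[Si](CC)(CC)OC(=O)CC(C)(C)O[Si](CC)(CC)CC | intermediate
8 | 3-methyl-3-(triethylsilyloxy)butanoic acid | CC[Si](CC)(CC)OC(C)(C)CC(=O)O | intermediate
9 | (R)-4-benzyloxazolidin-2-one | O=C1N[C@H](Cc2ccccc2)CO1 | starting material
10 | 3-methyl-3-(triethylsilyloxy)butanoic pivalic anhydride | CC[Si](CC)(CC)OC(C)(C)CC(=O)OC(=O)C(C)(C)C | intermediate
11 | (4R)-4-benzyl-3-[3-methyl-3-(triethylsilyloxy)butanoyl]-1,3-oxazolidin-2-one | CC[Si](CC)(CC)OC(C)(C)CC(=O)N1[C@H](Cc2ccccc2)COC1=O | intermediate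
12 | sodium (Z)-enolate of 11 | CC[Si](CC)(CC)OC(C)(C)/C=C(\[O-])N1[C@H](Cc2ccccc2)COC1=O.[Na+] | intermediate
13 | (4R)-4-benzyl-3-[(2R)-3-methyl-2-{[(5R)-2-methyl-5-(prop-1-en-2-yl)cyclopent-1-en-1-yl]methyl}-3-(triethylsilyloxy)butanoyl]-1,3-oxazolidin-2-one | C=C(C)[C@H]1CCC(C)=C1C[C@@H](C(=O)N2[C@H](Cc3ccccc3)COC2=O)C(C)(C)O[Si](CC)(CC)CC | intermediate
14 | (2R)-3-methyl-2-{[(5R)-2-methyl-5-(prop-1-en-2-yl)cyclopent-1-en-1-yl]methyl}-3-(triethylsilyloxy)butaneperoxoic acid | C=C(C)[C@H]1CCC(C)=C1C[C@@H](C(=O)OO)C(C)(C)O[Si](CC)(CC)CC | intermediate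
15 | (2R)-3-methyl-2-{[(5R)-2-methyl-5-(prop-1-en-2-yl)cyclopent-1-en-1-yl]methyl}-3-(triethylsilyloxy)butanoic acid | C=C(C)[C@H]1CCC(C)=C1C[C@@H](C(=O)O)C(C)(C)O[Si](CC)(CC)CC | intermediate
16 | Se-phenyl (2R)-3-methyl-2-{[(5R)-2-methyl-5-(prop-1-en-2-yl)cyclopent-1-en-1-yl]methyl}-3-(triethylsilyloxy)butaneselenoate | C=C(C)[C@H]1CCC(C)=C1C[C@@H](C(=O)[Se]c2ccccc2)C(C)(C)O[Si](CC)(CC)CC | intermediate
17 | (1R,7R,10S)-11-(triethylsilyloxy)guai-4-en-8-one | O=C1C[C@H](C)[C@H]2CCC(C)=C2C[C@@H]1C(C)(C)O[Si](CC)(CC)CC | intermediate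
18 | (1R,7S,8R,10S)-11-(triethylsilyloxy)guai-4-en-8-ol | O[C@@H]1C[C@H](C)[C@H]2CCC(C)=C2C[C@@H]1C(C)(C)O[Si](CC)(CC)CC | intermediate
19 | (1R,7S,8R,10S)-guai-4-ene-8,11-diol | O[C@@H]1C[C@H](C)[C@H]2CCC(C)=C2C[C@@H]1C(C)(C)O | intermediate
20 | (1R,7S,8R,10S)-11-hydroxyguai-4-en-8-yl 2-methylprop-2-enoate | C=C(C)C(=O)O[C@@H]1C[C@H](C)[C@H]2CCC(C)=C2C[C@@H]1C(C)(C)O | intermediate
21 | (1R,7S,8R,10S)-11-acetoxyguai-4-en-8-yl 2-methylprop-2-enoate | C=C(C)C(=O)O[C@@H]1C[C@H](C)[C@H]2CCC(C)=C2C[C@@H]1C(C)(C)OC(C)=O | intermediate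
22 | (1R,7S,8R,10S)-11-acetoxy-3-oxoguai-4-en-8-yl 2-methylprop-2-enoate (CNP0318307.1) | C=C(C)C(=O)O[C@@H]1C[C@H](C)[C@H]2CC(=O)C(C)=C2C[C@@H]1C(C)(C)OC(C)=O | target

Total step count: 14. Longest linear sequence: 12 steps (steps 1, 2, 3 and 6 to 14, from (S)-limonene); the imide branch adds steps 4 and 5.

Steps most likely to fail

Step 9. The acyl radical may be reduced by the silane before it cyclises, may lose carbon monoxide, or may abstract the doubly allylic C1–H, and the hydrogen transfer to the C10 radical may show poor facial selectivity. The fallback closes the same C8–C9 bond by a polar reaction and sets C10 in a separate step. It sets out from 13: LiBH4 (THF/MeOH, 0 °C) removes the auxiliary reductively to give primary alcohol F1, and Dess–Martin periodinane gives aldehyde F2. Me2AlCl (CH2Cl2, −78 °C) then promotes an intramolecular type 2 carbonyl-ene reaction, in which C8 bonds to C9 and a C14 hydrogen passes to oxygen, to give exocyclic-alkene alcohol F3. Hydrogenation over RhCl(PPh3)3 should reduce only the 1,1-disubstituted C10=C14 alkene, from the face remote from the C7 side chain, to give saturated alcohol F4. Dess–Martin oxidation of the C8 hydroxyl (either epimer) brings the sequence back to the route at 17.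

Step 6. C-alkylation of the congested enolate, which carries a fully substituted carbon next to the nucleophilic centre, may be slow, so that beta-elimination of silanolate from the enolate or its decomposition on warming takes over. The fallback reverses the roles so that the enolate is unhindered and has no beta leaving group. It sets out from 5: alkylation of the dilithium dianion of acetic acid (LiN(i-Pr)2, THF/DMPU) gives propanoic acid F5. Acylation of commercial (S)-4-benzyloxazolidin-2-one (O=C1N[C@@H](Cc2ccccc2)CO1) by the mixed-anhydride method of step 5 gives imide F6. The lithium Z-enolate (LiN(i-Pr)2, THF, −78 °C) is added to acetone and quenched cold with AcOH to give tertiary aldol F7. Because C11 instead of C6 now arrives on the chelated enolate face opposite the benzyl group, the auxiliary of the opposite series is required for 7R; the C7 epimers are diastereomers that can be separated at this stage. Silylation (Et3SiOTf, 2,6-lutidine) gives silyl ether F8, and LiOH/H2O2 cleavage as in step 7 brings the sequence back to the route at 15.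

Step 14. Oxidation may occur at the other allylic positions (the C6 methylene or the C1 methine) or go beyond the enone. The fallback divides the oxidation into an ene-type hydroxylation and a separate alcohol oxidation. It sets out from 21: catalytic SeO2 with t-BuOOH (CH2Cl2, rt), whose ene and sigmatropic steps favour the ring methylene on the less hindered side of the tetrasubstituted alkene, gives allylic alcohol F9, and MnO2 (CH2Cl2, rt) oxidises this to the enone, returning to the route at 22.

Further compounds

F1 | step 9 | (2S)-3-methyl-2-{[(5R)-2-methyl-5-(prop-1-en-2-yl)cyclopent-1-en-1-yl]methyl}-3-(triethylsilyloxy)butan-1-ol | C=C(C)[C@H]1CCC(C)=C1C[C@@H](CO)C(C)(C)O[Si](CC)(CC)CC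
F2 | step 9 | (2R)-3-methyl-2-{[(5R)-2-methyl-5-(prop-1-en-2-yl)cyclopent-1-en-1-yl]methyl}-3-(triethylsilyloxy)butanal | C=C(C)[C@H]1CCC(C)=C1C[C@@H](C=O)C(C)(C)O[Si](CC)(CC)CC
F3 | step 9 | (1R,7S)-11-(triethylsilyloxy)guaia-4,10(14)-dien-8-ol (C8 configuration open) | OC1CC(=C)[C@H]2CCC(C)=C2C[C@@H]1C(C)(C)O[Si](CC)(CC)CC
F4 | step 9 | (1R,7S,10S)-11-(triethylsilyloxy)guai-4-en-8-ol (C8 configuration open) | OC1C[C@H](C)[C@H]2CCC(C)=C2C[C@@H]1C(C)(C)O[Si](CC)(CC)CC
F5 | step 6 | 3-[(5R)-2-methyl-5-(prop-1-en-2-yl)cyclopent-1-en-1-yl]propanoic acid | C=C(C)[C@H]1CCC(C)=C1CCC(=O)O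
F6 | step 6 | (4S)-4-benzyl-3-{3-[(5R)-2-methyl-5-(prop-1-en-2-yl)cyclopent-1-en-1-yl]propanoyl}-1,3-oxazolidin-2-one | C=C(C)[C@H]1CCC(C)=C1CCC(=O)N2[C@@H](Cc3ccccc3)COC2=O
F7 | step 6 | (4S)-4-benzyl-3-[(2R)-3-hydroxy-3-methyl-2-{[(5R)-2-methyl-5-(prop-1-en-2-yl)cyclopent-1-en-1-yl]methyl}butanoyl]-1,3-oxazolidin-2-one | C=C(C)[C@H]1CCC(C)=C1C[C@@H](C(=O)N2[C@@H](Cc3ccccc3)COC2=O)C(C)(C)O
F8 | step 6 | (4S)-4-benzyl-3-[(2R)-3-methyl-2-{[(5R)-2-methyl-5-(prop-1-en-2-yl)cyclopent-1-en-1-yl]methyl}-3-(triethylsilyloxy)butanoyl]-1,3-oxazolidin-2-one | C=C(C)[C@H]1CCC(C)=C1C[C@@H](C(=O)N2[C@@H](Cc3ccccc3)COC2=O)C(C)(C)O[Si](CC)(CC)CC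
F9 | step 14 | (1R,7S,8R,10S)-11-acetoxy-3-hydroxyguai-4-en-8-yl 2-methylprop-2-enoate (C3 configuration open) | C=C(C)C(=O)O[C@@H]1C[C@H](C)[C@H]2CC(O)C(C)=C2C[C@@H]1C(C)(C)OC(C)=O
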